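Ring A is the central benzene, numbered here C-1 to C-6: C-1 carries the methide carbon Cm (with rings C and D), C-2 ring B, C-3 and C-4 hydrogen, C-5 CH2OH and C-6 the alkyne Cα≡Cβ–ring E. Since C-3 and C-4 are unsubstituted CH and the alkyne sits on C-6 beside C-1, the ring divides into a four-carbon diene C-3 to C-6 that already bears the alkyne and a two-carbon aryl alkynyl ketone that supplies C-1 and C-2.
Retrosynthetic cuts, in order: Cm=ring C (quinone methide back to a triarylcarbinol), Cm–aryl (aryllithium plus ketone), ring A between C-2 and C-3 and between C-1 and C-6 (Diels–Alder), C-6–Cα (Sonogashira), the bond between C-4 and C-5 (carbomagnesiation of propargyl alcohol), and both bonds at the ynone carbonyl carbon (carbonylative Sonogashira).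
Forward: rings B, C, D and E all come from 4-iodophenol; ring A is the only ring built, closed in step 8 and aromatised in step 9; the last aryl group is joined to Cm in step 10 and ring C turns quinoid in step 11.
Stereochemistry: the target has no stereocentre. The only element to control is the Z geometry of the diene (alkynyl trans to vinyl), set by chelation-controlled anti-carbomagnesiation and kept through iodination and coupling; the C-6 stereocentre of the cycloadduct is racemic and vanishes on aromatisation.

Key step: step 8

Remark: in the carbinol the two aryl groups on Cm are the same 4-oxyphenyl unit (rings C and D differ only after dehydration), so both are introduced as 4-(methoxymethoxy)phenyl; MOM = methoxymethyl.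

Step 1
Reactants: 1 4-iodophenol
Product: 2 1-iodo-4-(methoxymethoxy)benzene
Conditions: MOMCl, iPr2NEt, CH2Cl2, 0 °C → rt
Reagents that add atoms: chloromethyl methyl ether (MOMCl), COCCl
Why: Williamson-type O-alkylation of the phenol by the α-chloro ether under amine base should give the aryl MOM acetal, a group that tolerates the palladium, organometallic, Lewis-acid and DDQ steps ahead and falls off in the final acid step.

Step 2
Reactants: 2 1-iodo-4-(methoxymethoxy)benzene, 3 ethynyltrimethylsilane
Product: 4 {[4-(methoxymethoxy)phenyl]ethynyl}trimethylsilane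
Conditions: PdCl2(PPh3)2 (2 mol%), CuI (4 mol%), Et3N, THF, rt
Reagents that add atoms: none
Why: Sonogashira coupling of an aryl iodide with a terminal alkyne runs at room temperature, and the silyl cap prevents a second arylation.

Step 3
Reactants: 4 {[4-(methoxymethoxy)phenyl]ethynyl}trimethylsilane
Product: 5 1-ethynyl-4-(methoxymethoxy)benzene
Conditions: K2CO3 (cat.), MeOH, rt
Reagents that add atoms: none
Why: Base-catalysed protodesilylation (methanolysis of the C(sp)–Si bond) should free the terminal alkyne without touching the MOM acetal.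

Step 4
Reactants: 2 1-iodo-4-(methoxymethoxy)benzene, 5 1-ethynyl-4-(methoxymethoxy)benzene
Product: 6 1,3-bis[4-(methoxymethoxy)phenyl]prop-2-yn-1-one
Conditions: PdCl2(PPh3)2 (1 mol%), CO (1 atm), 0.5 M aq NH3 (2 equiv), THF, rt
Reagents that add atoms: carbon monoxide, [C-]#[O+]
Why: Carbonylative Sonogashira coupling, in which oxidative addition of the aryl iodide, CO insertion into the aryl–palladium bond and alkynylation of the acylpalladium species follow one another, should give the alkynyl ketone, and leaving out copper under a CO atmosphere holds back the direct aryl–alkyne coupling.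

Step 5
Reactants: 7 prop-2-yn-1-ol (propargyl alcohol), 8 vinylmagnesium bromide
Product: 10 (2Z)-2-(iodomethylidene)but-3-en-1-ol, via cyclic alkenylmagnesium alkoxide 9 (not isolated)
Conditions: 8 (3 equiv), CuI (10 mol%), THF–Et2O, −20 °C → rt; then I2, THF, −60 → 0 °C; aq NH4Cl/Na2S2O3
Reagents that add atoms: iodine, II
Why: Copper-catalysed anti-carbomagnesiation of a propargylic alcohol: the magnesium alkoxide steers the vinyl group to the internal alkyne carbon and keeps magnesium on the terminal carbon, cis to the CH2O group, in a five-membered chelate, so that iodinolysis with retention should give the Z iodide with iodine trans to the vinyl group.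

Step 6
Reactants: 10 (2Z)-2-(iodomethylidene)but-3-en-1-ol
Product: 11 (1Z)-1-iodo-2-[(methoxymethoxy)methyl]buta-1,3-diene
Conditions: MOMCl, iPr2NEt, CH2Cl2, 0 °C → rt
Reagents that add atoms: chloromethyl methyl ether (MOMCl), COCCl
Why: O-alkylation of the primary allylic alcohol with the α-chloro ether under amine base (MOM acetal formation) is routine and leaves the alkenyl iodide and the diene untouched.

Step 7
Reactants: 11 (1Z)-1-iodo-2-[(methoxymethoxy)methyl]buta-1,3-diene, 5 1-ethynyl-4-(methoxymethoxy)benzene
Product: 12 1-{(3Z)-4-[(methoxymethoxy)methyl]hexa-3,5-dien-1-yn-1-yl}-4-(methoxymethoxy)benzene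
Conditions: Pd(PPh3)4 (3 mol%), CuI (6 mol%), Et3N, THF, rt
Reagents that add atoms: none
Why: Sonogashira coupling of an alkenyl iodide proceeds with retention of the double-bond geometry, so the alkynyl group should end up trans to the vinyl group as the diene needs for its s-cis conformer.

Step 8
Reactants: 12 1-{(3Z)-4-[(methoxymethoxy)methyl]hexa-3,5-dien-1-yn-1-yl}-4-(methoxymethoxy)benzene, 6 1,3-bis[4-(methoxymethoxy)phenyl]prop-2-yn-1-one
Product: 13 racemic [5-[(methoxymethoxy)methyl]-2-[4-(methoxymethoxy)phenyl]-6-{[4-(methoxymethoxy)phenyl]ethynyl}cyclohexa-1,4-dien-1-yl][4-(methoxymethoxy)phenyl]methanone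
Conditions: ZnCl2 (1.2 equiv, 1 M in Et2O), BHT (cat.), CH2Cl2, 0 → 40 °C
Reagents that add atoms: none
Why: The step is a concerted but asynchronous [4+2] cycloaddition between the s-cis diene C-3=C-4–C-5=C-6 of 12 and the zinc-bound triple bond of 6, the closest known reaction type being the Lewis-acid-promoted Diels–Alder reaction of 1-substituted butadienes with alkynyl ketones. Ring A is closed by this single intermolecular cycloaddition, which forms the σ-bonds between C-2 and C-3 and between C-1 and C-6 suprafacially on both partners and leaves a cyclohexa-1,4-diene. The conjugating alkynyl group on C-6 puts the largest HOMO coefficient of the diene on the free terminus C-3, while the ketone (more so when bound to ZnCl2) puts the largest LUMO coefficient of the dienophile on the ring-B-bearing β-carbon C-2, so the bond from C-2 to C-3 should form ahead of the bond from C-1 to C-6 and the aroyl carbon should end up beside the alkynyl-bearing carbon. The selectivity the step needs is this ortho regiochemistry, and what secures it is the alkynyl terminus together with the polarised ynone outweighing the weaker, opposite pull of the CH2OMOM group on C-5; the Z geometry of 12 keeps the alkyne on the outer side of the diene so that the reactive conformer is not hindered. The one new stereocentre, C-6, has no controlling element, is formed as a racemate and is removed in step 9.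

Step 9
Reactants: 13 racemic [5-[(methoxymethoxy)methyl]-2-[4-(methoxymethoxy)phenyl]-6-{[4-(methoxymethoxy)phenyl]ethynyl}cyclohexa-1,4-dien-1-yl][4-(methoxymethoxy)phenyl]methanone
Product: 14 [3-[(methoxymethoxy)methyl]-6-[4-(methoxymethoxy)phenyl]-2-{[4-(methoxymethoxy)phenyl]ethynyl}phenyl][4-(methoxymethoxy)phenyl]methanone
Conditions: DDQ (1.1 equiv), toluene, rt
Reagents that add atoms: none
Why: Quinone dehydrogenation of a cyclohexa-1,4-diene, by hydride abstraction from the doubly allylic carbon C-3 or C-6 followed by proton loss, is driven by aromatisation and should be fast at room temperature, leaving the acetals and the alkyne alone.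

Step 10
Reactants: 14 [3-[(methoxymethoxy)methyl]-6-[4-(methoxymethoxy)phenyl]-2-{[4-(methoxymethoxy)phenyl]ethynyl}phenyl][4-(methoxymethoxy)phenyl]methanone, 2 1-iodo-4-(methoxymethoxy)benzene
Product: 16 {3-[(methoxymethoxy)methyl]-6-[4-(methoxymethoxy)phenyl]-2-{[4-(methoxymethoxy)phenyl]ethynyl}phenyl}bis[4-(methoxymethoxy)phenyl]methanol, via [4-(methoxymethoxy)phenyl]lithium 15 (not isolated)
Conditions: 2 (2.2 equiv), n-BuLi (2.1 equiv), THF, −78 °C; then 14, −78 → 0 °C; H2O
Reagents that add atoms: none
Why: Iodine–lithium exchange followed by 1,2-addition of the aryllithium to the non-enolisable diaryl ketone should give the triarylcarbinol, the rod-like alkyne on C-6 leaving one face of the twisted carbonyl group open.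

Step 11
Reactants: 16 {3-[(methoxymethoxy)methyl]-6-[4-(methoxymethoxy)phenyl]-2-{[4-(methoxymethoxy)phenyl]ethynyl}phenyl}bis[4-(methoxymethoxy)phenyl]methanol
Product: 18 selaginellin, via deprotected triarylcarbinol 17 (not isolated)
Conditions: 3 M aq HCl, THF, 40 °C; NaHCO3 work-up
Reagents that add atoms: none
Why: Acid-catalysed acetal hydrolysis removes the five MOM groups, and the triarylcarbinol then ionises to a carbenium ion stabilised by two para-hydroxyphenyl groups that loses a phenolic proton on neutralisation, an acid-catalysed dehydration to the quinone methide (fuchsone formation).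

Compound list
1 | 4-iodophenol | Oc1ccc(I)cc1 | starting material
2 | 1-iodo-4-(methoxymethoxy)benzene | COCOc1ccc(I)cc1 | intermediate
3 | ethynyltrimethylsilane | C#C[Si](C)(C)C | starting material
4 | {[4-(methoxymethoxy)phenyl]ethynyl}trimethylsilane | COCOc1ccc(C#C[Si](C)(C)C)cc1 | intermediate
5 | 1-ethynyl-4-(methoxymethoxy)benzene | COCOc1ccc(C#C)cc1 | intermediate
6 | 1,3-bis[4-(methoxymethoxy)phenyl]prop-2-yn-1-one | O=C(C#Cc1ccc(OCOC)cc1)c1ccc(OCOC)cc1 | intermediate
7 | prop-2-yn-1-ol (propargyl alcohol) | C#CCO | starting material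
8 | vinylmagnesium bromide | C=C[Mg]Br | starting material
9 | 4-ethenyl-5H-1,2-oxamagnesole (cyclic alkenylmagnesium alkoxide; magnesium on the former terminal alkyne carbon and cis to the CH2O group) | C=CC1=C[Mg]OC1 | intermediate (not isolated)
10 | (2Z)-2-(iodomethylidene)but-3-en-1-ol | C=C/C(CO)=C/I | intermediate
11 | (1Z)-1-iodo-2-[(methoxymethoxy)methyl]buta-1,3-diene | C=C/C(COCOC)=C/I | intermediate
12 | 1-{(3Z)-4-[(methoxymethoxy)methyl]hexa-3,5-dien-1-yn-1-yl}-4-(methoxymethoxy)benzene (alkynyl trans to vinyl) | C=C/C(COCOC)=C/C#Cc1ccc(OCOC)cc1 | intermediate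
13 | racemic [5-[(methoxymethoxy)methyl]-2-[4-(methoxymethoxy)phenyl]-6-{[4-(methoxymethoxy)phenyl]ethynyl}cyclohexa-1,4-dien-1-yl][4-(methoxymethoxy)phenyl]methanone | O=C(c1ccc(OCOC)cc1)C1=C(c2ccc(OCOC)cc2)CC=C(COCOC)C1C#Cc1ccc(OCOC)cc1 | intermediate
14 | [3-[(methoxymethoxy)methyl]-6-[4-(methoxymethoxy)phenyl]-2-{[4-(methoxymethoxy)phenyl]ethynyl}phenyl][4-(methoxymethoxy)phenyl]methanone | O=C(c1ccc(OCOC)cc1)c1c(-c2ccc(OCOC)cc2)ccc(COCOC)c1C#Cc1ccc(OCOC)cc1 | intermediate
15 | [4-(methoxymethoxy)phenyl]lithium | [Li]c1ccc(OCOC)cc1 | intermediate (not isolated)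
16 | {3-[(methoxymethoxy)methyl]-6-[4-(methoxymethoxy)phenyl]-2-{[4-(methoxymethoxy)phenyl]ethynyl}phenyl}bis[4-(methoxymethoxy)phenyl]methanol | OC(c1ccc(OCOC)cc1)(c1ccc(OCOC)cc1)c1c(-c2ccc(OCOC)cc2)ccc(COCOC)c1C#Cc1ccc(OCOC)cc1 | intermediate
17 | 4,4'-{hydroxy[3-(hydroxymethyl)-6-(4-hydroxyphenyl)-2-[(4-hydroxyphenyl)ethynyl]phenyl]methylene}diphenol | OCc1ccc(-c2ccc(O)cc2)c(C(O)(c2ccc(O)cc2)c2ccc(O)cc2)c1C#Cc1ccc(O)cc1 | intermediate (not isolated)
18 | selaginellin, 4-{[3-(hydroxymethyl)-6-(4-hydroxyphenyl)-2-[(4-hydroxyphenyl)ethynyl]phenyl](4-hydroxyphenyl)methylidene}cyclohexa-2,5-dien-1-one (no stereocentre) | O=C1C=CC(=C(c2ccc(O)cc2)c2c(-c3ccc(O)cc3)ccc(CO)c2C#Cc2ccc(O)cc2)C=C1 | target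

Total step count: 11.
Longest linear sequence: 8 steps (steps 1, 2, 3, 7, 8, 9, 10, 11, from 4-iodophenol).

Steps most likely to fail

1. Step 8. The triple bond of 6 lies between two electron-rich aryl groups, so the cycloaddition may be slower than oligomerisation of the dienyne. The orientation may also erode if the C-5 substituent and crowding between the aroyl group and the alkynyl terminus outweigh the frontier-orbital preference. The fallback sets out from alkyne 5 and comes back at ketone 14; it keeps the same ring-forming bonds but uses a formyl group as activator and brings in ring D afterwards. Alkyne 5 is lithiated (n-BuLi, THF, −78 °C) and formylated with DMF to the ynal 3-[4-(methoxymethoxy)phenyl]prop-2-ynal F1, a smaller and far more electrophilic dienophile with a more strongly polarised triple bond. Its Diels–Alder reaction with 12 (Me2AlCl, CH2Cl2, −78 °C, or warming in toluene) should give the racemic cyclohexa-1,4-diene-1-carbaldehyde F2. DDQ in toluene then gives the 2-alkynyl-6-arylbenzaldehyde F3. Aryllithium 15 (from 2 and n-BuLi) adds to the aldehyde to give the racemic diarylmethanol F4, and MnO2 in CH2Cl2 oxidises this doubly benzylic alcohol to 14.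

2. Step 5. Deprotonation of the terminal alkyne may compete with vinyl transfer, the transfer may stop short, and the small iodo diene may polymerise or be lost during iodinolysis and isolation. The fallback sets out from alkyne 5 and comes back at dienyne 12; the alkene geometry is then fixed by anti addition of bromine and two stereoretentive couplings instead of by a magnesium chelate. Commercial ethyl propiolate is brominated (Br2, CH2Cl2) to ethyl (2E)-2,3-dibromoprop-2-enoate F5. Sonogashira coupling with 5 (Pd(PPh3)4, CuI, Et3N, THF, rt) should take place at the β-bromide only, the more electrophilic and less hindered C–Br bond, giving the bromo enynoate ethyl (2E)-2-bromo-5-[4-(methoxymethoxy)phenyl]pent-2-en-4-ynoate F6 with the alkyne cis to the ester. i-Bu2AlH (CH2Cl2, −78 °C) reduces the ester to the bromo enynol (2E)-2-bromo-5-[4-(methoxymethoxy)phenyl]pent-2-en-4-yn-1-ol F7, and MOMCl/iPr2NEt gives its MOM ether 1-[(3E)-4-bromo-5-(methoxymethoxy)pent-3-en-1-yn-1-yl]-4-(methoxymethoxy)benzene F8. Stille coupling with tributyl(vinyl)stannane (Pd(PPh3)4, CuI, DMF, 60 °C) replaces bromine by vinyl with retention and gives 12.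

3. Step 10. Approach to a carbonyl group twisted between an aryl and an alkynyl substituent may be blocked, so that the aryllithium adds across the neighbouring alkyne instead or survives until the quench. The fallback sets out from ketone 14 and comes back at the target 18; the last aryl group then enters as a π-nucleophile attacking a carbenium ion, and the quinone methide is made by oxidation instead of dehydration. NaBH4 (THF–MeOH), small enough for the shielded carbonyl group, reduces 14 to the diarylmethanol F4 (the compound that the first fallback also passes through). In TFA–CH2Cl2 with excess phenol the alcohol ionises to a para-oxygen-stabilised diarylmethyl cation, which phenol captures at its para position (Friedel–Crafts alkylation). Without purification of the crude mixture, aqueous HCl in THF then completes removal of the MOM groups and gives the leuco triarylmethane 4,4'-{[3-(hydroxymethyl)-6-(4-hydroxyphenyl)-2-[(4-hydroxyphenyl)ethynyl]phenyl]methylene}diphenol F9. DDQ (1 equiv, THF, rt) abstracts the triarylmethane hydride, and loss of a phenolic proton gives 18.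

Further compounds
F1 | step 8 | 3-[4-(methoxymethoxy)phenyl]prop-2-ynal | O=CC#Cc1ccc(OCOC)cc1
F2 | step 8 | racemic 5-[(methoxymethoxy)methyl]-2-[4-(methoxymethoxy)phenyl]-6-{[4-(methoxymethoxy)phenyl]ethynyl}cyclohexa-1,4-diene-1-carbaldehyde | O=CC1=C(c2ccc(OCOC)cc2)CC=C(COCOC)C1C#Cc1ccc(OCOC)cc1
F3 | step 8 | 3-[(methoxymethoxy)methyl]-6-[4-(methoxymethoxy)phenyl]-2-{[4-(methoxymethoxy)phenyl]ethynyl}benzaldehyde | O=Cc1c(-c2ccc(OCOC)cc2)ccc(COCOC)c1C#Cc1ccc(OCOC)cc1
F4 | step 8 | racemic {3-[(methoxymethoxy)methyl]-6-[4-(methoxymethoxy)phenyl]-2-{[4-(methoxymethoxy)phenyl]ethynyl}phenyl}[4-(methoxymethoxy)phenyl]methanol | OC(c1ccc(OCOC)cc1)c1c(-c2ccc(OCOC)cc2)ccc(COCOC)c1C#Cc1ccc(OCOC)cc1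
F5 | step 5 | ethyl (2E)-2,3-dibromoprop-2-enoate | CCOC(=O)/C(Br)=C\Br
F6 | step 5 | ethyl (2E)-2-bromo-5-[4-(methoxymethoxy)phenyl]pent-2-en-4-ynoate | CCOC(=O)/C(Br)=C\C#Cc1ccc(OCOC)cc1
F7 | step 5 | (2E)-2-bromo-5-[4-(methoxymethoxy)phenyl]pent-2-en-4-yn-1-ol | OC/C(Br)=C\C#Cc1ccc(OCOC)cc1
F8 | step 5 | 1-[(3E)-4-bromo-5-(methoxymethoxy)pent-3-en-1-yn-1-yl]-4-(methoxymethoxy)benzene | COCOC/C(Br)=C\C#Cc1ccc(OCOC)cc1
F9 | step 10 | 4,4'-{[3-(hydroxymethyl)-6-(4-hydroxyphenyl)-2-[(4-hydroxyphenyl)ethynyl]phenyl]methylene}diphenol | OCc1ccc(-c2ccc(O)cc2)c(C(c2ccc(O)cc2)c2ccc(O)cc2)c1C#Cc1ccc(O)cc1
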